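**Plan**

- Retrosynthesis: after removal of a silyl group from the carbinol oxygen, ring A is cut at C1–C2 and C5–C6 into a four-carbon ketene-acetal silyloxydiene (C2–C5) and a two-carbon terminal ynone (C1, C6) that carries the whole hydroxylated side chain.
- Enabling feature: ring A has acyl at C1, OMe at C2, H at C3, OH at C4, prenyl at C5 and H at C6, which is the print a 1,1-dimethoxy-3-silyloxydiene with a prenyl-bearing terminus leaves on a terminal acetylenic ketone after loss of methanol.
- The ynone is cut at its C(=O)–C(sp) bond (Weinreb amide plus ethynylmagnesium bromide); the diene at its acyl–CH= bond (acid chloride plus 1,1-dimethoxyethene).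
- Forward: the amino acid is taken in four steps to the ynone and the unsaturated acid in three steps to the diene; the two are joined in the benzannulation that makes ring A, the only ring formed, and a desilylation finishes.
- Stereochemistry: the single S centre is the α-carbon of O-methyl-L-tyrosine, kept with net retention in the nitrous acid deamination (double inversion) and never enolised afterwards.

Key step: step 8

Remark: read from the SMILES, the carbinol centre is S (OH > C=O > CH2Ar > H), the same descriptor and spatial sense as the α-carbon of L-tyrosine, so a deamination with retention is what is required.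

**Route**

Step 1
Reactants: 1 O-methyl-L-tyrosine [(S)-2-amino-3-(4-methoxyphenyl)propanoic acid]
Product: 3 (S)-2-hydroxy-3-(4-methoxyphenyl)propanoic acid, via alpha-lactone 2 (not isolated)
Conditions: NaNO2, 1 M aq. H2SO4, 0 °C → rt
Reagents that add atoms: water, O
Why: Nitrous acid deamination of an α-amino acid goes with net retention, because the neighbouring carboxylate displaces dinitrogen with inversion to give the (R)-α-lactone 2 and water opens it at the same carbon with a second inversion, so the S centre of 1 should be carried into 3.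

Step 2
Reactants: 3 (S)-2-hydroxy-3-(4-methoxyphenyl)propanoic acid
Product: 4 (S)-2-hydroxy-N-methoxy-3-(4-methoxyphenyl)-N-methylpropanamide
Conditions: MeNH(OMe)·HCl, EDC·HCl, HOBt, N-methylmorpholine, CH2Cl2, 0 °C → rt
Reagents that add atoms: N,O-dimethylhydroxylamine hydrochloride, CNOC.Cl
Why: Carbodiimide/HOBt amide coupling (Weinreb amide formation) is selective for the amine over the secondary hydroxyl and needs no strong base, so the α-centre should not epimerise.

Step 3
Reactants: 4 (S)-2-hydroxy-N-methoxy-3-(4-methoxyphenyl)-N-methylpropanamide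
Product: 5 (S)-2-(tert-butyldimethylsilyloxy)-N-methoxy-3-(4-methoxyphenyl)-N-methylpropanamide
Conditions: TBSCl, imidazole, DMF, rt
Reagents that add atoms: tert-butyldimethylsilyl chloride, CC(C)(C)[Si](C)(C)Cl
Why: Imidazole-promoted silylation of a secondary alcohol is routine and gives a silyl ether that withstands the Grignard reagent and the thermal cycloaddition yet leaves with fluoride at the end.

Step 4
Reactants: 5 (S)-2-(tert-butyldimethylsilyloxy)-N-methoxy-3-(4-methoxyphenyl)-N-methylpropanamide; 6 ethynylmagnesium bromide
Product: 8 (S)-4-(tert-butyldimethylsilyloxy)-5-(4-methoxyphenyl)pent-1-yn-3-one, via bromomagnesium hemiaminal 7 (not isolated)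
Conditions: HC≡CMgBr (0.5 M in THF), THF, −20 → 0 °C; cannulated into 1 M aq. HCl, 0 °C
Reagents that add atoms: none
Why: Weinreb ketone synthesis, in which the acetylide adds once to give the chelated tetrahedral adduct 7 that releases the ynone only on quenching, while the inverse acidic quench protonates the liberated N,O-dimethylhydroxylamine before it can add to the terminal ynone and the non-enolising conditions leave the stereocentre untouched.

Step 5
Reactants: 9 5-methylhex-4-enoic acid
Product: 10 5-methylhex-4-enoyl chloride
Conditions: (COCl)2, cat. DMF, CH2Cl2, 0 °C → rt; evaporated, used crude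
Reagents that add atoms: oxalyl chloride, O=C(Cl)C(=O)Cl
Why: Acid chloride formation through the catalytic Vilsmeier-type chloroiminium species is mild enough to spare the trisubstituted alkene, and the by-products are gases.

Step 6
Reactants: 10 5-methylhex-4-enoyl chloride; 11 1,1-dimethoxyethene
Product: 12 1,1-dimethoxy-7-methylocta-1,6-dien-3-one
Conditions: Et3N, Et2O, 0 °C → rt
Reagents that add atoms: none
Why: C-Acylation of a ketene acetal, in which the nucleophilic CH2 terminus of 11 attacks the acid chloride and the amine removes the proton from the resulting dimethoxycarbenium ion, should give the push-pull acylketene acetal as is established for simple acid chlorides.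

Step 7
Reactants: 12 1,1-dimethoxy-7-methylocta-1,6-dien-3-one
Product: 14 (3Z)-1,1-dimethoxy-7-methyl-3-(trimethylsilyloxy)octa-1,3,6-triene, via lithium dienolate 13 (not isolated)
Conditions: LiN(iPr)2, THF, −78 °C; TMSCl, −78 °C → rt; pentane, filtration, evaporation (no aqueous work-up)
Reagents that add atoms: chlorotrimethylsilane, C[Si](C)(C)Cl
Why: Kinetic deprotonation at the only sp3 α-carbon of the acylketene acetal and O-silylation of the cross-conjugated enolate (silyl enol ether formation) should give mainly the 3Z diene, the isomer whose alkyl chain is cis to the silyloxy group and which can reach the s-cis conformation.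

Step 8
Reactants: 14 (3Z)-1,1-dimethoxy-7-methyl-3-(trimethylsilyloxy)octa-1,3,6-triene; 8 (S)-4-(tert-butyldimethylsilyloxy)-5-(4-methoxyphenyl)pent-1-yn-3-one
Product: 17 (S)-2-(tert-butyldimethylsilyloxy)-1-[4-hydroxy-2-methoxy-5-(3-methylbut-2-en-1-yl)phenyl]-3-(4-methoxyphenyl)propan-1-one (O-silyl lespeflorin C4), via cyclohexadiene ketal 15 (not isolated), via aryl trimethylsilyl ether 16 (not isolated)
Conditions: 14 (2 equiv), toluene, rt → 70 °C until 15 is consumed; then 0.5 M aq. HCl–THF, 0 °C
Reagents that add atoms: none
Why: The reaction is a strongly polarised, asynchronous normal-demand Diels–Alder cycloaddition in which the C4 terminus of 14 (the nucleophilic end of the silyl dienol ether, reinforced by the ketene acetal) bonds to the unsubstituted β-carbon of 8 and the acetal carbon C1 bonds to the α-carbon, and in the limit it is a Mukaiyama–Michael addition followed by collapse of the allenolate onto the dimethoxycarbenium ion. The closest known reaction type is the benzannulation of 1,1-dialkoxy-3-silyloxybuta-1,3-dienes with acetylenic esters and ketones to give resorcinol monoethers. Ring A closes intermolecularly as a (4+2) ring from the four diene carbons and the two alkyne carbons (in the stepwise picture the second bond forms by 6-exo-trig attack on the carbenium carbon), giving the cyclohexa-1,4-diene ketal 15. In 15 the ketal carbon and the ring hydrogen γ to the ketone stand 1,4 to each other, so methanol is lost on warming to give arene 16 before the cold acid wash, which then only cleaves the labile aryl O–SiMe3 bond to give phenol 17 with the methyl ether at C2 and the free hydroxyl at C4 already told apart. No new stereocentre remains in 17 (the sp3 ring carbon of 15 is flattened on aromatisation, so the diene geometry does not matter for the product), and the existing S centre is not enolised under neutral thermal conditions. The selectivity needed is regiochemical, acyl next to methoxy and prenyl next to hydroxyl, and it is secured by the match of the largest HOMO coefficient at diene C4 with the largest LUMO coefficient at the unhindered terminal carbon of the ynone; an excess of 14 offsets the slower reaction of a terminally substituted diene.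

Step 9
Reactants: 17 (S)-2-(tert-butyldimethylsilyloxy)-1-[4-hydroxy-2-methoxy-5-(3-methylbut-2-en-1-yl)phenyl]-3-(4-methoxyphenyl)propan-1-one
Product: 18 lespeflorin C4 [(S)-2-hydroxy-1-[4-hydroxy-2-methoxy-5-(3-methylbut-2-en-1-yl)phenyl]-3-(4-methoxyphenyl)propan-1-one]
Conditions: HF·pyridine, pyridine, THF, 0 °C → rt
Reagents that add atoms: none
Why: Fluoride-driven cleavage of the silyl ether (desilylation through the strong Si–F bond) in a pyridine-buffered, non-basic medium should free the carbinol without enolising the α-hydroxy ketone and without closing the ortho-prenylphenol to a chroman.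

**Compound list**

1 | O-methyl-L-tyrosine, (S)-2-amino-3-(4-methoxyphenyl)propanoic acid | COc1ccc(C[C@H](N)C(=O)O)cc1 | starting material
2 | (R)-3-(4-methoxybenzyl)oxiran-2-one (α-lactone) | COc1ccc(C[C@H]2OC2=O)cc1 | intermediate (not isolated)
3 | (S)-2-hydroxy-3-(4-methoxyphenyl)propanoic acid | COc1ccc(C[C@H](O)C(=O)O)cc1 | intermediate
4 | (S)-2-hydroxy-N-methoxy-3-(4-methoxyphenyl)-N-methylpropanamide | COc1ccc(C[C@H](O)C(=O)N(C)OC)cc1 | intermediate
5 | (S)-2-(tert-butyldimethylsilyloxy)-N-methoxy-3-(4-methoxyphenyl)-N-methylpropanamide | COc1ccc(C[C@H](O[Si](C)(C)C(C)(C)C)C(=O)N(C)OC)cc1 | intermediate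
6 | ethynylmagnesium bromide | C#C[Mg]Br | starting material
7 | bromomagnesium (4S)-4-(tert-butyldimethylsilyloxy)-3-[methoxy(methyl)amino]-5-(4-methoxyphenyl)pent-1-yn-3-olate (either configuration at C3) | COc1ccc(C[C@H](O[Si](C)(C)C(C)(C)C)C(O[Mg]Br)(C#C)N(C)OC)cc1 | intermediate (not isolated)
8 | (S)-4-(tert-butyldimethylsilyloxy)-5-(4-methoxyphenyl)pent-1-yn-3-one | COc1ccc(C[C@H](O[Si](C)(C)C(C)(C)C)C(=O)C#C)cc1 | intermediate
9 | 5-methylhex-4-enoic acid | CC(C)=CCCC(=O)O | starting material
10 | 5-methylhex-4-enoyl chloride | CC(C)=CCCC(=O)Cl | intermediate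
11 | 1,1-dimethoxyethene | C=C(OC)OC | starting material
12 | 1,1-dimethoxy-7-methylocta-1,6-dien-3-one | COC(OC)=CC(=O)CCC=C(C)C | intermediate
13 | lithium (3Z)-1,1-dimethoxy-7-methylocta-1,3,6-trien-3-olate | COC(OC)=C/C(O[Li])=C/CC=C(C)C | intermediate (not isolated)
14 | (3Z)-1,1-dimethoxy-7-methyl-3-(trimethylsilyloxy)octa-1,3,6-triene | COC(OC)=C/C(O[Si](C)(C)C)=C/CC=C(C)C | intermediate
15 | (2S)-2-(tert-butyldimethylsilyloxy)-1-[6,6-dimethoxy-3-(3-methylbut-2-en-1-yl)-4-(trimethylsilyloxy)cyclohexa-1,4-dien-1-yl]-3-(4-methoxyphenyl)propan-1-one (both epimers at ring C3) | COc1ccc(C[C@H](O[Si](C)(C)C(C)(C)C)C(=O)C2=CC(CC=C(C)C)C(O[Si](C)(C)C)=CC2(OC)OC)cc1 | intermediate (not isolated)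
16 | (S)-2-(tert-butyldimethylsilyloxy)-1-[2-methoxy-5-(3-methylbut-2-en-1-yl)-4-(trimethylsilyloxy)phenyl]-3-(4-methoxyphenyl)propan-1-one | COc1ccc(C[C@H](O[Si](C)(C)C(C)(C)C)C(=O)c2cc(CC=C(C)C)c(O[Si](C)(C)C)cc2OC)cc1 | intermediate (not isolated)
17 | (S)-2-(tert-butyldimethylsilyloxy)-1-[4-hydroxy-2-methoxy-5-(3-methylbut-2-en-1-yl)phenyl]-3-(4-methoxyphenyl)propan-1-one (O-silyl lespeflorin C4) | COc1ccc(C[C@H](O[Si](C)(C)C(C)(C)C)C(=O)c2cc(CC=C(C)C)c(O)cc2OC)cc1 | intermediate
18 | lespeflorin C4, (S)-2-hydroxy-1-[4-hydroxy-2-methoxy-5-(3-methylbut-2-en-1-yl)phenyl]-3-(4-methoxyphenyl)propan-1-one | COc1ccc(C[C@H](O)C(=O)c2cc(CC=C(C)C)c(O)cc2OC)cc1 | target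

**Step count**

Total: 9 steps. Longest linear sequence: 6 steps (steps 1, 2, 3, 4, 8, 9, from O-methyl-L-tyrosine); the diene branch is 3 steps (5, 6, 7).

**Steps most likely to fail**

1. Step 8. The cycloaddition at the alkyl-bearing diene terminus may be so slow that oligomerisation of the terminal ynone and hydrolysis of the diene outrun ring closure. The fallback sets out from 8 (with 11 as the source of the diene) and comes back at 17; it puts the prenyl group on after the benzannulation.
   - 11 would be acylated with acetyl chloride (Et3N, Et2O) to 4,4-dimethoxybut-3-en-2-one F1.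
   - F1 would be silylated (TMSCl, Et3N, cat. ZnCl2) to the unsubstituted and faster diene 1,1-dimethoxy-3-(trimethylsilyloxy)buta-1,3-diene F2.
   - F2 and 8 in toluene should give the cyclohexadiene ketal F3, which loses methanol to the aryl trimethylsilyl ether F4; the same cold acid wash would then give (S)-2-(tert-butyldimethylsilyloxy)-1-(4-hydroxy-2-methoxyphenyl)-3-(4-methoxyphenyl)propan-1-one F5.
   - Bromination with N-bromosuccinimide (MeCN, 0 °C) is expected at ring C5, ortho to the hydroxyl and para to the methoxy group, giving (S)-1-(5-bromo-4-hydroxy-2-methoxyphenyl)-2-(tert-butyldimethylsilyloxy)-3-(4-methoxyphenyl)propan-1-one F6.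
   - Stille coupling of F6 with tributyl(3-methylbut-2-en-1-yl)stannane (Pd(PPh3)4, a zerovalent palladium complex, DMF, 80 °C) would deliver 17.

2. Step 6. The amine may dehydrochlorinate the enolisable acid chloride to a ketene, or the dimethoxycarbenium intermediate may collapse to the β-keto ester, in competition with C-acylation. The fallback sets out from 11 and comes back at 12; it builds the chain by alkylation instead of acylation. 11 would be acylated with acetyl chloride (Et3N, Et2O), the simplest established case, to 4,4-dimethoxybut-3-en-2-one F1 (the same compound as in the fallback to step 8). Deprotonation at the methyl group (LiN(iPr)2, THF, −78 °C) would give lithium 4,4-dimethoxybuta-1,3-dien-2-olate F7, and C-alkylation with 1-bromo-3-methylbut-2-ene (α′-alkylation of a vinylogous ester-type enolate) would give 12.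

3. Step 4. The released N,O-dimethylhydroxylamine, or a second acetylide, may add in conjugate fashion to the terminal ynone during the reaction or the quench. The fallback sets out from 5 and comes back at 8; it changes the oxidation level so that no amine is present when the ynone forms. 5 would be reduced with iBu2AlH (THF, −78 °C) to (S)-2-(tert-butyldimethylsilyloxy)-3-(4-methoxyphenyl)propanal F8. Addition of HC≡CMgBr (THF, −78 → 0 °C, dilute HCl quench) would give (3RS,4S)-4-(tert-butyldimethylsilyloxy)-5-(4-methoxyphenyl)pent-1-yn-3-ol F9 as a mixture of carbinol epimers. Both epimers converge on oxidation with Dess–Martin periodinane (CH2Cl2, rt) to 8.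

**Further compounds**

F1 | step 8 | 4,4-dimethoxybut-3-en-2-one | COC(OC)=CC(C)=O
F2 | step 8 | 1,1-dimethoxy-3-(trimethylsilyloxy)buta-1,3-diene | COC(OC)=CC(=C)O[Si](C)(C)C
F3 | step 8 | (2S)-2-(tert-butyldimethylsilyloxy)-1-[6,6-dimethoxy-4-(trimethylsilyloxy)cyclohexa-1,4-dien-1-yl]-3-(4-methoxyphenyl)propan-1-one | COc1ccc(C[C@H](O[Si](C)(C)C(C)(C)C)C(=O)C2=CCC(O[Si](C)(C)C)=CC2(OC)OC)cc1
F4 | step 8 | (S)-2-(tert-butyldimethylsilyloxy)-1-[2-methoxy-4-(trimethylsilyloxy)phenyl]-3-(4-methoxyphenyl)propan-1-one | COc1ccc(C[C@H](O[Si](C)(C)C(C)(C)C)C(=O)c2ccc(O[Si](C)(C)C)cc2OC)cc1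
F5 | step 8 | (S)-2-(tert-butyldimethylsilyloxy)-1-(4-hydroxy-2-methoxyphenyl)-3-(4-methoxyphenyl)propan-1-one | COc1ccc(C[C@H](O[Si](C)(C)C(C)(C)C)C(=O)c2ccc(O)cc2OC)cc1
F6 | step 8 | (S)-1-(5-bromo-4-hydroxy-2-methoxyphenyl)-2-(tert-butyldimethylsilyloxy)-3-(4-methoxyphenyl)propan-1-one | COc1ccc(C[C@H](O[Si](C)(C)C(C)(C)C)C(=O)c2cc(Br)c(O)cc2OC)cc1
F7 | step 6 | lithium 4,4-dimethoxybuta-1,3-dien-2-olate | COC(OC)=CC(=C)O[Li]
F8 | step 4 | (S)-2-(tert-butyldimethylsilyloxy)-3-(4-methoxyphenyl)propanal | COc1ccc(C[C@H](O[Si](C)(C)C(C)(C)C)C=O)cc1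
F9 | step 4 | (3RS,4S)-4-(tert-butyldimethylsilyloxy)-5-(4-methoxyphenyl)pent-1-yn-3-ol | COc1ccc(C[C@H](O[Si](C)(C)C(C)(C)C)C(O)C#C)cc1
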